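I start from the leftover I expect at the end of these flasks, unused first nucleophile beside unused second nucleophile, and ask what that pair does to the intermediate on the way there.

    substrate ⇌ intermediate (K1 = 0.234, k1 = 2.78 × 10⁻⁴ /min, Ea1 = 113 kJ/mol, ΔH1 = −12.0 kJ/mol)
    first nucleophile + intermediate → target (k2 = 8.94 /M/min, Ea2 = 49.0 kJ/mol)
    second nucleophile + intermediate → other capture product (k3 = 9.35 /M/min, Ea3 = 41.0 kJ/mol)
    first nucleophile + protic impurity → quenched reagent (k4 = 0.0341 /M/min, Ea4 = 84.0 kJ/mol)
    first nucleophile + target ⇌ idle adduct, settled at all times (K5 = 2530 /M, ΔH5 = −16.0 kJ/mol)
    (constants at 35 °C)

common to all: substrate 20 mM; protic impurity 6.00 mM; time 2.5 d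
- Sunday's: first nucleophile 19.0 mM; second nucleophile 50.0 mM (fed, over 2.5 h); temperature 35 °C; all else is in the flask from the start; the feed brings no volume worth counting
- Friday's: first nucleophile 19.0 mM (fed, over 25 h); second nucleophile 50.0 mM; temperature 35 °C; all else is in the flask from the start; the feed brings no volume worth counting
- Saturday's: first nucleophile 19.0 mM; second nucleophile 50.0 mM; everything together at the start at 5 °C, warmed to 35 °C at 25 h
- Tuesday's: first nucleophile 19.0 mM; second nucleophile 50.0 mM (in portions, 5, over 25 h); temperature 35 °C; first portion at the start, last at 25 h
- Wednesday's: first nucleophile 19.0 mM; second nucleophile 50.0 mM; temperature 35 °C; everything together at the start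
- Monday's: first nucleophile 19.0 mM; second nucleophile 50.0 mM (fed, over 25 h); the addition at 5 °C, then warmed to 35 °C; the feed brings no volume worth counting

- amounts and yields of target count idle adduct too
- the list of constants is for 35 °C, to be carried to other temperatures by the activation energies and enthalpies

- the best flask by amount of target, in percent of the substrate charged; "all alike" if 1.5 percentage points covers them all (Sunday's / Friday's / Saturday's / Tuesday's / Wednesday's / Monday's / all alike)
- amount of target at the end, in percent of the substrate charged, Sunday's
- amount of target at the end, in percent of the substrate charged, Friday's
- amount of target at the end, in percent of the substrate charged, Saturday's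
- amount of target at the end, in percent of the substrate charged, Tuesday's
- amount of target at the end, in percent of the substrate charged, Wednesday's
- amount of target at the end, in percent of the substrate charged, Monday's

- The number I carry is the capture ratio, the rate constant of the second nucleophile times its amount over the rate constant of the first nucleophile times its amount, which at the full charges is 2.75; the target's share of the captured intermediate is one over one plus this ratio, and control crosses to the first nucleophile at a ratio of 1, where the second nucleophile stands at 0.956 times the first.
- Intermediate returns to substrate at 0.00119 /min but is captured at 0.637 /min with the charges in place, so I treat the substrate step as the rate-limiting step running one way, and in a flask held at 35 °C it turns over 63.2% of the substrate in 2.5 d.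
- My first way, for Wednesday's, holds the charges for the whole run, so the turnover times the target's share gives 16.9%.
- My second way, also for Wednesday's, keeps a balance: the equilibrium constant of the adduct step times the charged first nucleophile is 48, so at the start nearly all of any target binds another first nucleophile, and I book 2 first nucleophile per target plus the whole impurity.
- The first way's target then leaves 6.26 mM of first nucleophile and 40.7 mM of second nucleophile, a capture ratio of 6.81, and averaging the target's share at the start and at this end gives 12.5%.
- The two ways part, and the first one cheats, since it holds the first nucleophile at 19.0 mM while its own target, with the adduct, books 6.74 mM of it; the second cheats the other way, spending the whole impurity although the impurity's own half-life by the quench, with the first nucleophile held at its charge, is 0.743 d, which leaves 9.71% of the impurity after 2.5 d even at that full charge, so I commit to Wednesday's lying between 12.5% and 16.9%.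
- In Tuesday's the portions hold the second nucleophile at an average of 25.0 mM over the first 25 h, half the charge, which gives a capture ratio of 1.38 while 34.1% of the substrate turns over; with the end ratio for the remaining turnover I reckon 18.1% for Tuesday's, more than either way gives for Wednesday's, and I leave the other flasks unreckoned.
- The forecast names Tuesday's as best, with 14.4% for Sunday's, 10.5% for Friday's, 10.4% for Saturday's, 18.4% for Tuesday's, 13.7% for Wednesday's and 10.5% for Monday's, on the ground that “Holding back the second nucleophile in portions keeps that ratio high while the first nucleophile is still plentiful”.
- The simulation gives Tuesday's as best, with 14.3% for Sunday's, 10.9% for Friday's, 10.1% for Saturday's, 18.6% for Tuesday's, 13.7% for Wednesday's and 10.2% for Monday's, so the forecast stands, and Wednesday's falls between my two ways.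
- In Tuesday's the capture ratio reads 3.5 at 0.951 d and 5.9 at 2.50 d, both higher than the 2.75 of the full charges, and Tuesday's leads Sunday's by 4.3 percentage points.
- For the neighbour of Tuesday's charged with 76 mM of first nucleophile, the capture ratio at full charges falls to 0.688, below the crossing, and the turnover times the target's share gives 37.4%. The simulation of that flask gives 40.9%, and target is the species holding most of the substrate there.

All constants come from no measurement; the rest is arithmetic.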